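The 2,3-dihydrobenzofuran is cut at C3–C3a and O1–C2. Ring A, which carries O1 on C7a and C3 on the adjacent C3a, is treated as the enol of cyclohexane-1,3-dione, and C2 (aryl) with C3 (carboxyl) as a caffeoyl alkene. One manganese-mediated radical–polar annulation joins the two pieces, closes the furan ring and sets C2 and C3 trans, while a chelated oxazolidinone imide on the alkene is to select the face. Its precursor is the N-cinnamoyl oxazolidinone with a silyl-protected catechol. Ring A is later aromatised, oxygenated at C7 and coupled at C4 by a Heck reaction. Only silyl groups are removed at the end, so the acrylate never meets hydrogen.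

Key step: step 3

Assumption: danshensu is used as the free (R)-acid (the commercial sodium salt is acidified first). Benzofuran numbering (O1, C2, C3, C3a, C4–C7, C7a) is used for the bicyclic core throughout.

Step 1
Reactants: 1 caffeic acid
Product: 3 (E)-3-[3,4-bis(triisopropylsilyloxy)phenyl]acrylic acid, via silyl ester 2 (not isolated)
Conditions: TIPSCl (3.3 equiv), imidazole, DMF, rt → 40 °C; then K2CO3, THF/MeOH/H2O, 0 °C
Reagents that add atoms: triisopropylsilyl chloride, CC(C)[Si](Cl)(C(C)C)C(C)C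
Why: Silyl chloride/imidazole silylation covers both phenols and the carboxyl group, and brief carbonate hydrolysis cleaves only the far more labile silyl ester; triisopropylsilyl ethers are chosen because they should survive the oxidative, acidic and mildly basic steps ahead and come off with fluoride, whereas a hydrogenolysis-labile group could not be removed next to the acrylate double bond.

Step 2
Reactants: 3 (E)-3-[3,4-bis(triisopropylsilyloxy)phenyl]acrylic acid; 4 4-benzyloxazolidin-2-one of the sense that gives the (2S,3S) product in step 3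
Product: 6 4-benzyl-3-{(E)-3-[3,4-bis(triisopropylsilyloxy)phenyl]acryloyl}oxazolidin-2-one, via mixed pivalic anhydride 5 (not isolated)
Conditions: PivCl, Et3N, THF, −20 °C; then 4, LiCl, −20 °C → rt
Reagents that add atoms: none
Why: N-Acylation of the oxazolidinone through the mixed pivalic anhydride with LiCl/Et3N is a standard route to N-enoyl imides and should leave the E alkene and the aryl silyl ethers untouched.

Step 3
Reactants: 6 4-benzyl-3-{(E)-3-[3,4-bis(triisopropylsilyloxy)phenyl]acryloyl}oxazolidin-2-one; 7 cyclohexane-1,3-dione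
Product: 8 4-benzyl-3-{(2S,3S)-2-[3,4-bis(triisopropylsilyloxy)phenyl]-4-oxo-2,3,4,5,6,7-hexahydrobenzofuran-3-carbonyl}oxazolidin-2-one
Conditions: Mn(OAc)3·2H2O (2.5 equiv), Yb(OTf)3 (1.2 equiv), CF3CH2OH, 0 °C → rt, 7 (1.3 equiv) added slowly
Reagents that add atoms: none
Why: Trivalent manganese turns the enol of 7 into its electrophilic C2 radical, which adds to the alkene carbon next to the imide carbonyl of 6 (the position that leaves a benzylic radical), and a second Mn(OAc)3 oxidises that radical to the benzylic cation stabilised by the para silyloxy group. The enol oxygen then traps the cation in a 5-exo-trig closure (the quinoid C2=aryl bond is the exocyclic π bond and the enol C3a=C7a lies inside the new ring), which completes the dihydrofuran. The closest known reaction type is the Mn(OAc)3 or (NH4)2Ce(NO3)6 oxidative [3+2] annulation of cyclic 1,3-diones with cinnamic esters and amides to trans-2-aryl-3-acyl dihydrofurans, applied here to an N-cinnamoyl oxazolidinone. C3 is set in the C–C bond formation: Yb(OTf)3 is to hold the imide as its chelate with the two carbonyls syn and the enoyl unit s-cis, the auxiliary enantiomer is chosen so that its benzyl group then covers the Re face of the α-carbon, and attack on the Si face gives 3S. C2 is set in the ring closure, in which the aryl group takes the side opposite the bulky acyl group (trans, 2S), and any cis isomer can equilibrate through the benzylic cation. The step needs regioselectivity (secured by the radical-stabilising aryl group), trans selectivity (secured as stated) and facial selectivity, which rests on the chelated rotamer and is the single element not yet demonstrated for this auxiliary; slow addition of 7 is meant to keep the polar, Lewis-acid-promoted conjugate addition of the dione from competing.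

Step 4
Reactants: 8 4-benzyl-3-{(2S,3S)-2-[3,4-bis(triisopropylsilyloxy)phenyl]-4-oxo-2,3,4,5,6,7-hexahydrobenzofuran-3-carbonyl}oxazolidin-2-one
Product: 10 4-benzyl-3-{(2S,3S)-2-[3,4-bis(triisopropylsilyloxy)phenyl]-4-hydroxy-2,3-dihydrobenzofuran-3-carbonyl}oxazolidin-2-one, via silyl dienol ether 9 (not isolated)
Conditions: TMSOTf (1.2 equiv), Et3N, CH2Cl2, 0 °C; then Pd(OAc)2 (1.1 equiv), MeCN, rt
Reagents that add atoms: none
Why: Soft enolisation of the vinylogous ester gives the cross-conjugated silyl dienol ether, and Saegusa–Ito oxidation (palladation at C5, β-hydride loss from C6) gives the 2,4-dienone that tautomerises to the C4 phenol; the neutral conditions avoid both base-induced opening of the dihydrofuran and oxidants able to dehydrogenate C2–C3, so the two stereocentres should stay intact.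

Step 5
Reactants: 10 4-benzyl-3-{(2S,3S)-2-[3,4-bis(triisopropylsilyloxy)phenyl]-4-hydroxy-2,3-dihydrobenzofuran-3-carbonyl}oxazolidin-2-one
Product: 12 (2S,3S)-2-[3,4-bis(triisopropylsilyloxy)phenyl]-4-hydroxy-2,3-dihydrobenzofuran-3-carboxylic acid, via peroxy acid 11 (not isolated)
Conditions: LiOH·H2O (3 equiv), 30% H2O2, THF/H2O, 0 °C; then aq. Na2SO3; then 1 M HCl to pH 3
Reagents that add atoms: hydrogen peroxide, OO
Why: Lithium hydroperoxide attacks the exocyclic imide carbonyl selectively even in hindered acyl oxazolidinones (standard auxiliary hydrolysis) and sulfite reduces the peracid; the cleavage is placed after aromatisation so that O1 is only a poor, phenoxide-type leaving group for β-elimination from C3, and the bulky silyl ethers should tolerate the short cold exposure.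

Step 6
Reactants: 12 (2S,3S)-2-[3,4-bis(triisopropylsilyloxy)phenyl]-4-hydroxy-2,3-dihydrobenzofuran-3-carboxylic acid
Product: 14 (2S,3S)-2-[3,4-bis(triisopropylsilyloxy)phenyl]-4,7-dihydroxy-2,3-dihydrobenzofuran-3-carboxylic acid, via para-quinone 13 (not isolated)
Conditions: K2NO(SO3)2 (2.5 equiv), KH2PO4 buffer, acetone/H2O, 0 °C → rt; then Na2S2O4, EtOAc/H2O, rt
Reagents that add atoms: potassium nitrosodisulfonate, [K+].[K+].[O]N(S(=O)(=O)[O-])S(=O)(=O)[O-]
Why: Teuber oxidation of a phenol with a free para position gives the para-quinone, here with the new oxygen on C7, and dithionite reduces it at once to the hydroquinone; with C3 carrying a carboxylate and not an ester or imide, the C3–H should not be acidic enough for the quinone to tautomerise toward the benzofuran.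

Step 7
Reactants: 14 (2S,3S)-2-[3,4-bis(triisopropylsilyloxy)phenyl]-4,7-dihydroxy-2,3-dihydrobenzofuran-3-carboxylic acid
Product: 15 triisopropylsilyl (2S,3S)-2-[3,4-bis(triisopropylsilyloxy)phenyl]-4-hydroxy-7-(triisopropylsilyloxy)-2,3-dihydrobenzofuran-3-carboxylate
Conditions: TIPSCl (2.1 equiv), imidazole, degassed DMF, 0 °C, argon
Reagents that add atoms: triisopropylsilyl chloride, CC(C)[Si](Cl)(C(C)C)C(C)C
Why: The bulky silyl chloride caps the carboxyl group (as a silyl ester) and the exposed C7 hydroxyl, which is also the more acidic one (ortho to O1), whereas the C4 hydroxyl is flanked by the substituted C3 and can hydrogen-bond to the C3 carbonyl; steric discrimination of the two hydroxyls of an unsymmetrical hydroquinone by a bulky silyl chloride is standard practice.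

Step 8
Reactants: 15 triisopropylsilyl (2S,3S)-2-[3,4-bis(triisopropylsilyloxy)phenyl]-4-hydroxy-7-(triisopropylsilyloxy)-2,3-dihydrobenzofuran-3-carboxylate
Product: 16 triisopropylsilyl (2S,3S)-2-[3,4-bis(triisopropylsilyloxy)phenyl]-7-(triisopropylsilyloxy)-4-(trifluoromethylsulfonyloxy)-2,3-dihydrobenzofuran-3-carboxylate
Conditions: Tf2O, pyridine, CH2Cl2, −20 → 0 °C
Reagents that add atoms: trifluoromethanesulfonic anhydride, O=S(=O)(OS(=O)(=O)C(F)(F)F)C(F)(F)F
Why: O-Triflation of the one remaining phenol with Tf2O/pyridine is routine, and the silyl ester keeps the carboxyl group from forming a mixed anhydride.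

Step 9
Reactants: 17 (R)-3-(3,4-dihydroxyphenyl)-2-hydroxypropanoic acid (danshensu)
Product: 18 methyl (R)-3-(3,4-dihydroxyphenyl)-2-hydroxypropanoate
Conditions: MeOH, H2SO4 (cat.), 40 °C
Reagents that add atoms: methanol, CO
Why: Fischer esterification forms the methyl ester without touching the carbinol stereocentre or the catechol.

Step 10
Reactants: 18 methyl (R)-3-(3,4-dihydroxyphenyl)-2-hydroxypropanoate
Product: 19 methyl (R)-3-[3,4-bis(triisopropylsilyloxy)phenyl]-2-hydroxypropanoate
Conditions: TIPSCl (2.1 equiv), imidazole, DMF, 0 °C → rt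
Reagents that add atoms: triisopropylsilyl chloride, CC(C)[Si](Cl)(C(C)C)C(C)C
Why: Chemoselective O-silylation: the bulky silyl chloride reacts with the two phenols and should leave the hindered, electron-poor secondary α-hydroxy ester free.

Step 11
Reactants: 19 methyl (R)-3-[3,4-bis(triisopropylsilyloxy)phenyl]-2-hydroxypropanoate
Product: 20 methyl (R)-2-(acryloyloxy)-3-[3,4-bis(triisopropylsilyloxy)phenyl]propanoate
Conditions: acryloyl chloride, Et3N, CH2Cl2, −10 → 0 °C
Reagents that add atoms: acryloyl chloride, C=CC(=O)Cl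
Why: O-Acylation of the secondary alcohol with an acid chloride and amine base at low temperature forms the acrylate without involving the stereocentre.

Step 12
Reactants: 16 triisopropylsilyl (2S,3S)-2-[3,4-bis(triisopropylsilyloxy)phenyl]-7-(triisopropylsilyloxy)-4-(trifluoromethylsulfonyloxy)-2,3-dihydrobenzofuran-3-carboxylate; 20 methyl (R)-2-(acryloyloxy)-3-[3,4-bis(triisopropylsilyloxy)phenyl]propanoate
Product: 21 triisopropylsilyl (2S,3S)-2-[3,4-bis(triisopropylsilyloxy)phenyl]-4-{(E)-3-[(R)-3-(3,4-bis(triisopropylsilyloxy)phenyl)-1-methoxy-1-oxopropan-2-yloxy]-3-oxoprop-1-enyl}-7-(triisopropylsilyloxy)-2,3-dihydrobenzofuran-3-carboxylate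
Conditions: Pd(OAc)2 (10 mol %), dppp (12 mol %), Et3N, DMF, 80 °C
Reagents that add atoms: none
Why: Mizoroki–Heck coupling of an aryl triflate with an acrylate gives the (E)-cinnamate by syn insertion and syn β-hydride elimination, and the tertiary amine is too weak a base to deprotonate C3 or the lactate α-carbon.

Step 13
Reactants: 21 triisopropylsilyl (2S,3S)-2-[3,4-bis(triisopropylsilyloxy)phenyl]-4-{(E)-3-[(R)-3-(3,4-bis(triisopropylsilyloxy)phenyl)-1-methoxy-1-oxopropan-2-yloxy]-3-oxoprop-1-enyl}-7-(triisopropylsilyloxy)-2,3-dihydrobenzofuran-3-carboxylate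
Product: 22 (2S,3S)-2-(3,4-dihydroxyphenyl)-4-{(E)-3-[(R)-3-(3,4-dihydroxyphenyl)-1-methoxy-1-oxopropan-2-yloxy]-3-oxoprop-1-enyl}-7-hydroxy-2,3-dihydrobenzofuran-3-carboxylic acid (target)
Conditions: HF·pyridine, pyridine, THF, 0 °C → rt
Reagents that add atoms: none
Why: Fluoride-mediated desilylation cleaves the five aryl silyl ethers and the silyl ester in one operation under buffered, slightly acidic conditions that should leave the methyl ester, the enoate, its double bond and the base-sensitive dihydrobenzofuran untouched.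

Compound list

1 | caffeic acid, (E)-3-(3,4-dihydroxyphenyl)acrylic acid | O=C(O)/C=C/c1ccc(O)c(O)c1 | starting material
2 | triisopropylsilyl (E)-3-[3,4-bis(triisopropylsilyloxy)phenyl]acrylate | CC(C)[Si](C(C)C)(C(C)C)OC(=O)/C=C/c1ccc(O[Si](C(C)C)(C(C)C)C(C)C)c(O[Si](C(C)C)(C(C)C)C(C)C)c1 | intermediate
3 | (E)-3-[3,4-bis(triisopropylsilyloxy)phenyl]acrylic acid | O=C(O)/C=C/c1ccc(O[Si](C(C)C)(C(C)C)C(C)C)c(O[Si](C(C)C)(C(C)C)C(C)C)c1 | intermediate
4 | 4-benzyloxazolidin-2-one (one enantiomer; the structures of 4, 6, 8–10 and F1 do not show its hand) | O=C1OCC(Cc2ccccc2)N1 | starting material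
5 | (E)-3-[3,4-bis(triisopropylsilyloxy)phenyl]acrylic pivalic anhydride | CC(C)(C)C(=O)OC(=O)/C=C/c1ccc(O[Si](C(C)C)(C(C)C)C(C)C)c(O[Si](C(C)C)(C(C)C)C(C)C)c1 | intermediate
6 | 4-benzyl-3-{(E)-3-[3,4-bis(triisopropylsilyloxy)phenyl]acryloyl}oxazolidin-2-one | O=C1OCC(Cc2ccccc2)N1C(=O)/C=C/c1ccc(O[Si](C(C)C)(C(C)C)C(C)C)c(O[Si](C(C)C)(C(C)C)C(C)C)c1 | intermediate
7 | cyclohexane-1,3-dione | O=C1CCCC(=O)C1 | starting material
8 | 4-benzyl-3-{(2S,3S)-2-[3,4-bis(triisopropylsilyloxy)phenyl]-4-oxo-2,3,4,5,6,7-hexahydrobenzofuran-3-carbonyl}oxazolidin-2-one | O=C1CCCC2=C1[C@H](C(=O)N1C(=O)OCC1Cc1ccccc1)[C@@H](c1ccc(O[Si](C(C)C)(C(C)C)C(C)C)c(O[Si](C(C)C)(C(C)C)C(C)C)c1)O2 | intermediate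
9 | 4-benzyl-3-{(2S,3S)-2-[3,4-bis(triisopropylsilyloxy)phenyl]-4-(trimethylsilyloxy)-2,3,6,7-tetrahydrobenzofuran-3-carbonyl}oxazolidin-2-one | C[Si](C)(C)OC1=CCCC2=C1[C@H](C(=O)N1C(=O)OCC1Cc1ccccc1)[C@@H](c1ccc(O[Si](C(C)C)(C(C)C)C(C)C)c(O[Si](C(C)C)(C(C)C)C(C)C)c1)O2 | intermediate
10 | 4-benzyl-3-{(2S,3S)-2-[3,4-bis(triisopropylsilyloxy)phenyl]-4-hydroxy-2,3-dihydrobenzofuran-3-carbonyl}oxazolidin-2-one | Oc1cccc2c1[C@H](C(=O)N1C(=O)OCC1Cc1ccccc1)[C@@H](c1ccc(O[Si](C(C)C)(C(C)C)C(C)C)c(O[Si](C(C)C)(C(C)C)C(C)C)c1)O2 | intermediate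
11 | (2S,3S)-2-[3,4-bis(triisopropylsilyloxy)phenyl]-4-hydroxy-2,3-dihydrobenzofuran-3-carboperoxoic acid | Oc1cccc2c1[C@H](C(=O)OO)[C@@H](c1ccc(O[Si](C(C)C)(C(C)C)C(C)C)c(O[Si](C(C)C)(C(C)C)C(C)C)c1)O2 | intermediate
12 | (2S,3S)-2-[3,4-bis(triisopropylsilyloxy)phenyl]-4-hydroxy-2,3-dihydrobenzofuran-3-carboxylic acid | Oc1cccc2c1[C@H](C(=O)O)[C@@H](c1ccc(O[Si](C(C)C)(C(C)C)C(C)C)c(O[Si](C(C)C)(C(C)C)C(C)C)c1)O2 | intermediate
13 | (2S,3S)-2-[3,4-bis(triisopropylsilyloxy)phenyl]-4,7-dioxo-2,3,4,7-tetrahydrobenzofuran-3-carboxylic acid | O=C1C=CC(=O)C2=C1[C@H](C(=O)O)[C@@H](c1ccc(O[Si](C(C)C)(C(C)C)C(C)C)c(O[Si](C(C)C)(C(C)C)C(C)C)c1)O2 | intermediate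
14 | (2S,3S)-2-[3,4-bis(triisopropylsilyloxy)phenyl]-4,7-dihydroxy-2,3-dihydrobenzofuran-3-carboxylic acid | Oc1ccc(O)c2c1[C@H](C(=O)O)[C@@H](c1ccc(O[Si](C(C)C)(C(C)C)C(C)C)c(O[Si](C(C)C)(C(C)C)C(C)C)c1)O2 | intermediate
15 | triisopropylsilyl (2S,3S)-2-[3,4-bis(triisopropylsilyloxy)phenyl]-4-hydroxy-7-(triisopropylsilyloxy)-2,3-dihydrobenzofuran-3-carboxylate | Oc1ccc(O[Si](C(C)C)(C(C)C)C(C)C)c2c1[C@H](C(=O)O[Si](C(C)C)(C(C)C)C(C)C)[C@@H](c1ccc(O[Si](C(C)C)(C(C)C)C(C)C)c(O[Si](C(C)C)(C(C)C)C(C)C)c1)O2 | intermediate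
16 | triisopropylsilyl (2S,3S)-2-[3,4-bis(triisopropylsilyloxy)phenyl]-7-(triisopropylsilyloxy)-4-(trifluoromethylsulfonyloxy)-2,3-dihydrobenzofuran-3-carboxylate | O=S(=O)(Oc1ccc(O[Si](C(C)C)(C(C)C)C(C)C)c2c1[C@H](C(=O)O[Si](C(C)C)(C(C)C)C(C)C)[C@@H](c1ccc(O[Si](C(C)C)(C(C)C)C(C)C)c(O[Si](C(C)C)(C(C)C)C(C)C)c1)O2)C(F)(F)F | intermediate
17 | (R)-3-(3,4-dihydroxyphenyl)-2-hydroxypropanoic acid (danshensu) | O=C(O)[C@H](O)Cc1ccc(O)c(O)c1 | starting material
18 | methyl (R)-3-(3,4-dihydroxyphenyl)-2-hydroxypropanoate | COC(=O)[C@H](O)Cc1ccc(O)c(O)c1 | intermediate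
19 | methyl (R)-3-[3,4-bis(triisopropylsilyloxy)phenyl]-2-hydroxypropanoate | COC(=O)[C@H](O)Cc1ccc(O[Si](C(C)C)(C(C)C)C(C)C)c(O[Si](C(C)C)(C(C)C)C(C)C)c1 | intermediate
20 | methyl (R)-2-(acryloyloxy)-3-[3,4-bis(triisopropylsilyloxy)phenyl]propanoate | COC(=O)[C@H](OC(=O)C=C)Cc1ccc(O[Si](C(C)C)(C(C)C)C(C)C)c(O[Si](C(C)C)(C(C)C)C(C)C)c1 | intermediate
21 | triisopropylsilyl (2S,3S)-2-[3,4-bis(triisopropylsilyloxy)phenyl]-4-{(E)-3-[(R)-3-(3,4-bis(triisopropylsilyloxy)phenyl)-1-methoxy-1-oxopropan-2-yloxy]-3-oxoprop-1-enyl}-7-(triisopropylsilyloxy)-2,3-dihydrobenzofuran-3-carboxylate | COC(=O)[C@@H](Cc1ccc(O[Si](C(C)C)(C(C)C)C(C)C)c(O[Si](C(C)C)(C(C)C)C(C)C)c1)OC(=O)/C=C/c1ccc(O[Si](C(C)C)(C(C)C)C(C)C)c2c1[C@H](C(=O)O[Si](C(C)C)(C(C)C)C(C)C)[C@@H](c1ccc(O[Si](C(C)C)(C(C)C)C(C)C)c(O[Si](C(C)C)(C(C)C)C(C)C)c1)O2 | intermediate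
22 | (2S,3S)-2-(3,4-dihydroxyphenyl)-4-{(E)-3-[(R)-3-(3,4-dihydroxyphenyl)-1-methoxy-1-oxopropan-2-yloxy]-3-oxoprop-1-enyl}-7-hydroxy-2,3-dihydrobenzofuran-3-carboxylic acid | COC(=O)[C@@H](Cc1ccc(O)c(O)c1)OC(=O)/C=C/c1ccc(O)c2c1[C@H](C(=O)O)[C@@H](c1ccc(O)c(O)c1)O2 | target

Total step count: 13. Longest linear sequence: 10 steps (steps 1–8, 12 and 13, from caffeic acid).

Steps most likely to fail

Step 3. The two faces of the alkene may not be told apart (the chelate may be populated too little, or the unbound imide may react faster than the bound one), and the Lewis acid may divert the dione into polar conjugate addition at the benzylic carbon. The fallback gives up induction and uses the auxiliary as a resolving handle. It sets out from 6 and 7, which are combined under the classical Lewis-acid-free conditions (Mn(OAc)3·2H2O, AcOH, 50 °C) established for cinnamic amides. Both trans products are expected, namely 8 and its diastereomer 4-benzyl-3-{(2R,3R)-2-[3,4-bis(triisopropylsilyloxy)phenyl]-4-oxo-2,3,4,5,6,7-hexahydrobenzofuran-3-carbonyl}oxazolidin-2-one F1. Because they differ in their relation to the fixed centre of the auxiliary, they are separated by chromatography or crystallisation, and the route is rejoined at 8.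

Step 12. Oxidative addition and insertion at the hindered, electron-rich C4 triflate may be slow, so that triflate hydrolysis, acrylate polymerisation or amine-induced opening of the dihydrofuran take over. The fallback makes the aryl–carbon bond by a base-free Stille coupling and attaches the ester side chain by olefin metathesis. It sets out from 16: tributyl(vinyl)stannane, Pd(PPh3)4 and LiCl in dioxane at 90 °C should give triisopropylsilyl (2S,3S)-2-[3,4-bis(triisopropylsilyloxy)phenyl]-7-(triisopropylsilyloxy)-4-vinyl-2,3-dihydrobenzofuran-3-carboxylate F3. Cross-metathesis of F3 with acrylate 20 (second-generation Grubbs catalyst, CH2Cl2, 40 °C) should then give the E enoate and rejoins the route at 21.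

Step 5. Hydroxide or hydroperoxide may strip the aryl silyl ethers or open the dihydrofuran by β-elimination from C3 before the hindered imide is cleaved. The fallback exchanges the auxiliary for an allyl ester under non-aqueous, weakly basic conditions and removes that ester under neutral palladium catalysis. It sets out from 10: bromomagnesium allyl oxide (allyl alcohol, MeMgBr, THF, 0 °C; the magnesium alkoxide transesterification of acyl oxazolidinones) should give allyl (2S,3S)-2-[3,4-bis(triisopropylsilyloxy)phenyl]-4-hydroxy-2,3-dihydrobenzofuran-3-carboxylate F2. Pd(PPh3)4 and morpholine in THF at room temperature (Tsuji–Trost deallylation) then release the acid and rejoin the route at 12.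

Further compounds

F1 | step 3 | 4-benzyl-3-{(2R,3R)-2-[3,4-bis(triisopropylsilyloxy)phenyl]-4-oxo-2,3,4,5,6,7-hexahydrobenzofuran-3-carbonyl}oxazolidin-2-one | O=C1CCCC2=C1[C@@H](C(=O)N1C(=O)OCC1Cc1ccccc1)[C@H](c1ccc(O[Si](C(C)C)(C(C)C)C(C)C)c(O[Si](C(C)C)(C(C)C)C(C)C)c1)O2
F2 | step 5 | allyl (2S,3S)-2-[3,4-bis(triisopropylsilyloxy)phenyl]-4-hydroxy-2,3-dihydrobenzofuran-3-carboxylate | Oc1cccc2c1[C@H](C(=O)OCC=C)[C@@H](c1ccc(O[Si](C(C)C)(C(C)C)C(C)C)c(O[Si](C(C)C)(C(C)C)C(C)C)c1)O2
F3 | step 12 | triisopropylsilyl (2S,3S)-2-[3,4-bis(triisopropylsilyloxy)phenyl]-7-(triisopropylsilyloxy)-4-vinyl-2,3-dihydrobenzofuran-3-carboxylate | C=Cc1ccc(O[Si](C(C)C)(C(C)C)C(C)C)c2c1[C@H](C(=O)O[Si](C(C)C)(C(C)C)C(C)C)[C@@H](c1ccc(O[Si](C(C)C)(C(C)C)C(C)C)c(O[Si](C(C)C)(C(C)C)C(C)C)c1)O2
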